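(The numbers are assumed; the flask was simulated.)

The trap here is to count 1.30 equivalents of partner as plenty and to treat every captured pair as target.

    substrate ⇌ tight pair (K1 = 0.0047, k1 = 0.28 s⁻¹, Ea1 = 90.0 kJ mol⁻¹, ΔH1 = −40.0 kJ mol⁻¹)
    partner + tight pair → target (k2 = 6.8 × 10⁵ L mol⁻¹ s⁻¹, Ea2 = 19.0 kJ mol⁻¹)
    partner + protic impurity → quenched reagent (k3 = 960 L mol⁻¹ s⁻¹, Ea3 = 46.0 kJ mol⁻¹)
    target ⇌ isomer of the product B (K4 = 0.57, k4 = 0.77 s⁻¹, Ea4 = 97.0 kJ mol⁻¹, ΔH4 = −38.0 kJ mol⁻¹)
    partner + loose pair → isomer of the product A (k5 = 2.0 × 10⁶ L mol⁻¹ s⁻¹, Ea5 = 20.0 kJ mol⁻¹)
    tight pair ⇌ loose pair (K6 = 2.5, k6 = 9600 s⁻¹, Ea6 = 54.0 kJ mol⁻¹, ΔH6 = −31.0 kJ mol⁻¹)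
    (constants at 100 °C)

| setting | elm | cedar | ash |
|---|---|---|---|
| substrate | 5.0 mM | 5.0 mM | 5.0 mM |
| partner | 6.50 mM | 6.50 mM | 6.50 mM |
| protic impurity | 2.50 mM | 2.50 mM | 2.50 mM |
| temperature | 100 °C | 130 °C | 70 °C |
| time | 10 s | 10 s | 10 s |

- the best flask by amount of target, in percent of the substrate charged; "all alike" if 1.5 percentage points covers them all (elm / cedar / ash / all alike)
- amount of target at the end, in percent of the substrate charged, elm
- amount of target at the end, in percent of the substrate charged, cedar
- amount of target at the end, in percent of the substrate charged, ash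

- all constants are for 100 °C and move with temperature by the activation energies and enthalpies

Turn the constants into times, in elm first. Partner meets the protic impurity within 0.160 s, while substrate opens to the tight pair in about 3.57 s, so the impurity is served much sooner. Partner is the limiting reagent: 4.00 mM remains for the pairs, a budget of 80.0% of the substrate. Opening is the rate-limiting step, since capture at that c(partner) takes 0.368 ms, far less than the 16.8 ms a tight pair needs to close again. Elm should spend its budget in about 5.75 s, within its 10 s.

But the tight pair also leaks to the loose pair in 0.104 ms, faster than the 0.368 ms of capture at that c(partner), so two extreme flasks bracket the outcome. With c(partner) near zero, the pairs have time to equilibrate, and the share reaching target is 12.0%. With c(partner) held at 4.00 mM, a loose pair is mostly taken before it can return, and the share of captured pairs that goes to target, the target share (a selectivity), is 29.5%, from the rates of capture, leak, return and loss at that level. In the real elm c(partner) falls as the flask works, so I expect it to start near the second extreme and end near the first, and I take the middle.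

Target and isomer of the product B relax in 0.327 s, much shorter than the run, leaving 63.7% as target. My figure for elm is therefore 10.6%, between 6.12% and 15.0%. Step 1 runs 110 times faster from ash to cedar. Placing elm midway, ash opens in roughly 37.3 s, longer than its 10 s, so ash should use up far less than the budget. Cedar has the same budget, and with −38.0 kJ mol⁻¹ and −31.0 kJ mol⁻¹ heat moves both equilibria back toward target and tight pair. My order is cedar, elm, ash.

The forecast also names cedar, with 11.7% (10.3% to 13.2%) in elm, 16.7% (15% to 18.5%) in cedar and 7.2% (6.3% to 8.2%) in ash, holding that “the tight-to-loose leak sends most of the pair to product A”.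

The flasks give 11.2% in elm, 17.1% in cedar and 6.77% in ash, so cedar is best; elm ends with 80.3% conversion and partner at 0% of its charge. Elm's target and isomer of the product B make 22.0% of its three products, between 12.0% and 29.5%. The neighbour flask, elm with 16 mM of partner, ends with 55.0% of that charge, so the target share there runs from 52.2% down to 43.2%, and the same reading there gives 48.0%.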